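**Strategy**

The route rests on forming the C5–O bond last. A 6,7,8-trimethoxyflavone whose ring A carries a single C–H bond (C5–H) is assembled from a hydroxyacetophenone and O-tosylated isovanillic acid chloride. The key step exploits the peri relationship between that C5–H of ring A and the C4 carbonyl oxygen of the pyranone ring C: the ketone chelates ruthenium, a five-membered metallacycle forms, and oxidation installs the missing C5 oxygen in one operation without closing a ring. The precursor is 6,7,8,4'-tetramethoxy-3'-(tosyloxy)flavone (12), whose electron-poor sulfonate shields ring B. Methylation of the new chelated 5-hydroxyl and sulfonate cleavage finish the target.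

Key step: step 7

Remark: all compounds are achiral, so no stereocentre has to be set; the C5 oxygen of 14 is taken to come from a trifluoroacetate ligand delivered by PhI(OCOCF3)2 (exchange with the CF3CO2H medium would give the same ester 13).

**Route**

Step 1
Reactants: 1 2,3,4-trimethoxybenzaldehyde
Product: 3 2,3,4-trimethoxyphenol, via 2,3,4-trimethoxyphenyl formate 2 (not isolated)
Conditions: 30% aq. H2O2 (1.3 equiv), cat. H2SO4, MeOH, rt
Reagents that add atoms: hydrogen peroxide, OO
Why: Dakin oxidation (Baeyer–Villiger-type aryl migration in the peroxide adduct of the aldehyde) is favoured by the ortho and para methoxy groups, and formate 2 should be methanolysed in the same acidic medium.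

Step 2
Reactants: 3 2,3,4-trimethoxyphenol
Product: 5 1-(2-hydroxy-3,4,5-trimethoxyphenyl)ethanone, via difluoroboron chelate 4 (not isolated)
Conditions: AcOH, BF3·OEt2 (3 equiv), 90 °C; then EtOH–H2O, reflux
Reagents that add atoms: acetic acid, CC(=O)O
Why: BF3-mediated Friedel–Crafts acetylation of the Fries type should place the acetyl group at C6 of 3, ortho to the hydroxyl and para to the 3-methoxy group, because only this position leads to the six-membered boron chelate 4, which is then hydrolysed to 5.

Step 3
Reactants: 6 isovanillic acid (3-hydroxy-4-methoxybenzoic acid); 7 p-toluenesulfonyl chloride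
Product: 8 4-methoxy-3-(tosyloxy)benzoic acid
Conditions: NaOH (2.5 equiv), THF–H2O, 0 °C to rt; then aq. HCl to pH 2
Reagents that add atoms: none
Why: Schotten–Baumann sulfonylation of the phenoxide should be clean because any mixed carboxylic–sulfonic anhydride is hydrolysed back to the carboxylate in the aqueous base, and acidification releases the acid.

Step 4
Reactants: 8 4-methoxy-3-(tosyloxy)benzoic acid
Product: 9 4-methoxy-3-(tosyloxy)benzoyl chloride
Conditions: SOCl2, cat. DMF, toluene, 70 °C; evaporate
Reagents that add atoms: thionyl chloride, O=S(Cl)Cl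
Why: Acyl chloride formation through the chlorosulfite with Vilsmeier-type catalysis by DMF leaves the aryl sulfonate and the methyl ether untouched.

Step 5
Reactants: 5 1-(2-hydroxy-3,4,5-trimethoxyphenyl)ethanone; 9 4-methoxy-3-(tosyloxy)benzoyl chloride
Product: 11 1-(2-hydroxy-3,4,5-trimethoxyphenyl)-3-[4-methoxy-3-(tosyloxy)phenyl]propane-1,3-dione (expected mainly as its chelated enol), via dilithium phenoxide enolate 10 (not isolated)
Conditions: LiN(SiMe3)2 (3.2 equiv), THF, −78 to −10 °C; then 9, −78 °C to rt; aq. HCl
Reagents that add atoms: none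
Why: Claisen-type C-aroylation of the ketone enolate, in which the non-nucleophilic amide base forms dianion 10 without attacking the sulfonate, the enolate carbon takes the acid chloride and the third equivalent of base holds the product as its diketonate, reaches in one flask the diketone of a Baker–Venkataraman sequence.

Step 6
Reactants: 11 the 1,3-diketone
Product: 12 6,7,8,4'-tetramethoxy-3'-(tosyloxy)flavone (2-[4-methoxy-3-(tosyloxy)phenyl]-6,7,8-trimethoxy-4H-chromen-4-one)
Conditions: cat. H2SO4, AcOH, 95 °C
Reagents that add atoms: none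
Why: Acid-catalysed cyclodehydration of the o-hydroxyaryl 1,3-diketone (phenol oxygen adds to the protonated aroyl carbonyl, then water is lost) forms the 4-pyranone, and aryl sulfonates and aryl methyl ethers tolerate these conditions.

Step 7
Reactants: 12 6,7,8,4'-tetramethoxy-3'-(tosyloxy)flavone
Product: 14 5-hydroxy-6,7,8,4'-tetramethoxy-3'-(tosyloxy)flavone, via C5 trifluoroacetate ester 13 (not isolated)
Conditions: [RuCl2(p-cymene)]2 (5 mol %), PhI(OCOCF3)2 (2 equiv), CF3CO2H–(CF3CO)2O, 80 °C; evaporate; Me2S, CH2Cl2, 0 °C; then aq. NaHCO3–MeOH, rt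
Reagents that add atoms: [bis(trifluoroacetoxy)iodo]benzene, O=C(OI(OC(=O)C(F)(F)F)c1ccccc1)C(F)(F)F
Why: Chloride–trifluoroacetate exchange on [RuCl2(p-cymene)]2 gives a divalent ruthenium carboxylate that binds the C4 carbonyl oxygen and cleaves the peri C5–H bond by carboxylate-assisted concerted metalation–deprotonation, forming a five-membered ruthenacycle (Ru, C5, C4a, C4, O); PhI(OCOCF3)2 oxidises this to a tetravalent ruthenium trifluoroacetate, C–O reductive elimination gives ester 13 and returns divalent ruthenium, and 13 is hydrolysed to 14 at work-up. The closest known reaction type is the ketone-directed ruthenium-catalysed ortho C–H oxygenation of aryl ketones with trivalent iodine oxidants, which has been shown at C5 of flavones and chromones with this reagent set. No ring is closed and no stereocentre is created. The selectivity needed is for C5 over C3 and over the three C–H bonds of ring B: C5–H is the only C–H bond on ring A and the only one the carbonyl oxygen can reach through a five-membered chelate, while the sulfonate and the C2 enone keep ring B too electron-poor for direct attack by the oxidant. (CF3CO)2O keeps the medium dry and holds the new oxygen as an electron-poor ester, and the remaining oxidant is reduced before hydrolysis, so that the para-related 5-oxygen and 8-methoxy pair of ring A should not be oxidised to a quinone.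

Step 8
Reactants: 14 5-hydroxy-6,7,8,4'-tetramethoxy-3'-(tosyloxy)flavone
Product: 15 5,6,7,8,4'-pentamethoxy-3'-(tosyloxy)flavone
Conditions: Me2SO4 (2 equiv), K2CO3 (3 equiv), acetone, reflux
Reagents that add atoms: dimethyl sulfate, COS(=O)(=O)OC
Why: Williamson O-methylation under prolonged reflux is the standard way to alkylate the hydrogen-bonded 5-hydroxyl of a flavone, and the aryl sulfonate is stable to carbonate in acetone.

Step 9
Reactants: 15 5,6,7,8,4'-pentamethoxy-3'-(tosyloxy)flavone
Product: 16 3'-demethylnobiletin (3'-hydroxy-5,6,7,8,4'-pentamethoxyflavone)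
Conditions: KOH (5 equiv), MeOH–H2O (4:1), 60 °C; then 1 M HCl to pH 4
Reagents that add atoms: none
Why: Alkaline hydrolysis of the aryl sulfonate by attack at sulfur (S–O cleavage) releases the 3'-phenoxide, which is protonated on acidification, while the moderate temperature should limit attack on the pyranone.

**Compound list**

1 | 2,3,4-trimethoxybenzaldehyde | COc1ccc(C=O)c(OC)c1OC | starting material
2 | 2,3,4-trimethoxyphenyl formate | COc1ccc(OC=O)c(OC)c1OC | intermediate (not isolated)
3 | 2,3,4-trimethoxyphenol | COc1ccc(O)c(OC)c1OC | intermediate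
4 | difluoroboron chelate of 5 (boron bridges the phenol oxygen and the ketone oxygen) | CC1=[O+][B-](F)(F)Oc2c(OC)c(OC)c(OC)cc12 | intermediate (not isolated)
5 | 1-(2-hydroxy-3,4,5-trimethoxyphenyl)ethanone | CC(=O)c1cc(OC)c(OC)c(OC)c1O | intermediate
6 | isovanillic acid (3-hydroxy-4-methoxybenzoic acid) | COc1ccc(C(=O)O)cc1O | starting material
7 | p-toluenesulfonyl chloride | Cc1ccc(S(=O)(=O)Cl)cc1 | starting material
8 | 4-methoxy-3-(tosyloxy)benzoic acid | COc1ccc(C(=O)O)cc1OS(=O)(=O)c1ccc(C)cc1 | intermediate
9 | 4-methoxy-3-(tosyloxy)benzoyl chloride | COc1ccc(C(=O)Cl)cc1OS(=O)(=O)c1ccc(C)cc1 | intermediate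
10 | dilithium phenoxide enolate of 5 | [Li+].[Li+].C=C([O-])c1cc(OC)c(OC)c(OC)c1[O-] | intermediate (not isolated)
11 | 1-(2-hydroxy-3,4,5-trimethoxyphenyl)-3-[4-methoxy-3-(tosyloxy)phenyl]propane-1,3-dione | COc1ccc(C(=O)CC(=O)c2cc(OC)c(OC)c(OC)c2O)cc1OS(=O)(=O)c1ccc(C)cc1 | intermediate
12 | 6,7,8,4'-tetramethoxy-3'-(tosyloxy)flavone | COc1ccc(-c2cc(=O)c3cc(OC)c(OC)c(OC)c3o2)cc1OS(=O)(=O)c1ccc(C)cc1 | intermediate (key-step precursor)
13 | 6,7,8,4'-tetramethoxy-3'-(tosyloxy)flavon-5-yl trifluoroacetate | COc1ccc(-c2cc(=O)c3c(OC(=O)C(F)(F)F)c(OC)c(OC)c(OC)c3o2)cc1OS(=O)(=O)c1ccc(C)cc1 | intermediate (not isolated)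
14 | 5-hydroxy-6,7,8,4'-tetramethoxy-3'-(tosyloxy)flavone | COc1ccc(-c2cc(=O)c3c(O)c(OC)c(OC)c(OC)c3o2)cc1OS(=O)(=O)c1ccc(C)cc1 | intermediate (key-step product)
15 | 5,6,7,8,4'-pentamethoxy-3'-(tosyloxy)flavone | COc1ccc(-c2cc(=O)c3c(OC)c(OC)c(OC)c(OC)c3o2)cc1OS(=O)(=O)c1ccc(C)cc1 | intermediate
16 | 3'-demethylnobiletin (3'-hydroxy-5,6,7,8,4'-pentamethoxyflavone) | COc1ccc(-c2cc(=O)c3c(OC)c(OC)c(OC)c(OC)c3o2)cc1O | target

**Step count**

Total steps: 9. Longest linear sequence: 7 steps (1, 2, 5, 6, 7, 8, 9; the ring B branch 3, 4, 5–9 is equally long).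

**Steps most likely to fail**

Step 7. Non-directed one-electron oxidation of the electron-rich ring A by the trivalent iodine reagent (oxidative coupling, or demethylation towards a quinone) may outpace the ruthenium cycle, and the flanking 6-methoxy group may slow metalation at C5–H. The fallback sets out from 5, returns at 15 and bypasses steps 7 and 8 by placing the C5 oxygen on the acetophenone before the flavone is built. Bromination of 5 at its only ring C–H (NBS, MeCN, 0 °C) should give 1-(2-bromo-6-hydroxy-3,4,5-trimethoxyphenyl)ethanone F1. Ullmann-type copper-mediated methanolysis (NaOMe, CuBr, MeOH–DMF, 110 °C) should then give 1-(2-hydroxy-3,4,5,6-tetramethoxyphenyl)ethanone F2. C-aroylation of F2 with 9 under the conditions of step 5 should give 1-(2-hydroxy-3,4,5,6-tetramethoxyphenyl)-3-[4-methoxy-3-(tosyloxy)phenyl]propane-1,3-dione F3, and cyclodehydration as in step 6 should give 15.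

Step 2. Acylation at C5 of 3 (ortho and para to methoxy groups) may compete with the chelation-controlled attack at C6, or the Lewis acid may cleave a methyl ether at 90 °C. The fallback sets out from 3 and returns at 5. O-Methylation of 3 (Me2SO4, K2CO3, acetone, reflux) should give 1,2,3,4-tetramethoxybenzene F4, whose two free positions are equivalent by symmetry. Friedel–Crafts acetylation (AcCl, AlCl3, CH2Cl2, 0 °C) should give 1-(2,3,4,5-tetramethoxyphenyl)ethanone F5. Chelation-controlled cleavage of the single methyl ether ortho to the carbonyl (BCl3, CH2Cl2, 0 °C) should return 5.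

Step 9. Hydroxide or methoxide may add to C2 of the pyranone and open ring C, with retro-Claisen cleavage following, faster than it attacks sulfur. The fallback sets out from 14 and returns at 16, moving the basic sulfonate cleavage to a stage where the chromone is protected as its 5-phenoxide and making the last deprotection neutral. Treatment of 14 with KOH in MeOH–H2O should give 5,3'-dihydroxy-6,7,8,4'-tetramethoxyflavone F6. Selective benzylation of the unchelated 3'-hydroxyl (BnBr 1.05 equiv, K2CO3, DMF, rt) should give 3'-benzyloxy-5-hydroxy-6,7,8,4'-tetramethoxyflavone F7. Methylation of the 5-hydroxyl (Me2SO4, K2CO3, acetone, reflux) should give 3'-benzyloxy-5,6,7,8,4'-pentamethoxyflavone F8, and hydrogenolysis (H2, Pd/C, EtOAc) should give 16.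

**Further compounds**

F1 | step 7 | 1-(2-bromo-6-hydroxy-3,4,5-trimethoxyphenyl)ethanone | CC(=O)c1c(Br)c(OC)c(OC)c(OC)c1O
F2 | step 7 | 1-(2-hydroxy-3,4,5,6-tetramethoxyphenyl)ethanone | CC(=O)c1c(OC)c(OC)c(OC)c(OC)c1O
F3 | step 7 | 1-(2-hydroxy-3,4,5,6-tetramethoxyphenyl)-3-[4-methoxy-3-(tosyloxy)phenyl]propane-1,3-dione | COc1ccc(C(=O)CC(=O)c2c(OC)c(OC)c(OC)c(OC)c2O)cc1OS(=O)(=O)c1ccc(C)cc1
F4 | step 2 | 1,2,3,4-tetramethoxybenzene | COc1ccc(OC)c(OC)c1OC
F5 | step 2 | 1-(2,3,4,5-tetramethoxyphenyl)ethanone | CC(=O)c1cc(OC)c(OC)c(OC)c1OC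
F6 | step 9 | 5,3'-dihydroxy-6,7,8,4'-tetramethoxyflavone | COc1ccc(-c2cc(=O)c3c(O)c(OC)c(OC)c(OC)c3o2)cc1O
F7 | step 9 | 3'-benzyloxy-5-hydroxy-6,7,8,4'-tetramethoxyflavone | COc1ccc(-c2cc(=O)c3c(O)c(OC)c(OC)c(OC)c3o2)cc1OCc1ccccc1
F8 | step 9 | 3'-benzyloxy-5,6,7,8,4'-pentamethoxyflavone | COc1ccc(-c2cc(=O)c3c(OC)c(OC)c(OC)c(OC)c3o2)cc1OCc1ccccc1
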